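**Plan**

1. Retrosynthesis: remove the C8 acyl group, the C13 methylene and the C2=C3 unsaturation, open the lactone to a C12 acetal, and take C7–H/C8–OH back to a Z C7=C8 alkene. The central cut is C9–C10 with O11–C7 re-formed, which contracts the ten-membered carbocycle to a 2-vinyltetrahydropyran bearing a diazo ethyl ketone. The pyran is then cut at O11–C7, C6–C7 and C3–C4.
2. Enabling feature: the furanone oxygen O11 spans C3 and C10 of the C1–C10 ring (an 11-oxabicyclo[6.2.1]undecane). The five-membered ring O11–C3–C2–C1–C10 and the nine-membered ether O11–C3…C10 are what an oxonium ylide of a C7-vinyl tetrahydropyran (O11, C3–C7) gives when C10 moves from oxygen to C9.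
3. Forward order: open chain (crotylboration, alkenyl–aldehyde coupling), then the tetrahydropyran (O11–C7), then the five-membered ketone ring and the nine-membered oxacycle together in the carbenoid step, then the cis-γ-lactone (C6–O–C12), and the furanone double bond last.
4. Stereochemistry: C3/C4 from a reagent-controlled syn-crotylboration; C6 from an oxazaborolidine reduction; C10 relayed from C3 through the ether bridge; C7/C8 from syn hydroboration of the Z alkene on the face fixed by C6; the side-chain centre from (S)-2-methylglycidol.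

Key step: step 20

**Remarks**

- Atoms are labelled by germacrane numbering (C1–C15, O11 = furanone oxygen) in all intermediates. TBS = tert-butyldimethylsilyl, TES = triethylsilyl, PMB = 4-methoxybenzyl.
- Assumption: the C1 carbinol centre made after the key step is drawn as the epimer expected from hydride attack on the side of the ether bridge; it is oxidised again later, so its configuration is immaterial.
- The C6 epimers formed in the alkenyl–aldehyde coupling are carried together and converge on oxidation.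
- The three starting materials and diazoethane (used as a fresh ethereal solution) are taken as available.

**Route**

Step 1
Reactants: 1 4,4-dimethoxybut-1-yne
Product: 3 5,5-dimethoxypent-2-yn-1-ol, via lithium acetylide 2 (not isolated)
Conditions: n-BuLi, THF, −78 °C; (CH2O)n, −78 °C → rt; NH4Cl (aq)
Reagents that add atoms: formaldehyde (as paraformaldehyde), C=O
Why: Deprotonation of the terminal alkyne and addition of the acetylide to formaldehyde (alkynylation of an aldehyde) should give the propargylic alcohol, the acetal being inert to n-BuLi.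

Step 2
Reactants: 3 5,5-dimethoxypent-2-yn-1-ol
Product: 5 (Z)-3-iodo-5,5-dimethoxypent-2-en-1-ol, via alkenylaluminate 4 (not isolated)
Conditions: NaAlH2(OCH2CH2OMe)2, THF, 0 °C → rt; then I2, THF, −78 °C
Reagents that add atoms: iodine, II
Why: Alkoxide-directed trans-hydroalumination of a propargylic alcohol puts hydride on C8 and aluminium on C7 within a five-membered aluminate, and iodinolysis of the C–Al bond with retention should give the Z iodoalkene only.

Step 3
Reactants: 6 (S)-2-methylglycidol
Product: 7 (S)-3-(benzyloxy)-2-methylpropane-1,2-diol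
Conditions: BnOH (5 equiv.), NaH (0.2 equiv.), THF, 0 → 60 °C
Reagents that add atoms: benzyl alcohol, OCc1ccccc1
Why: Base-catalysed SN2 opening of the epoxide by benzyl alkoxide at the unsubstituted CH2 terminus leaves the quaternary stereocentre untouched (the Payne isomer of this epoxy alcohol is the same compound).

Step 4
Reactants: 7 (S)-3-(benzyloxy)-2-methylpropane-1,2-diol
Product: 8 (R)-4-[(benzyloxy)methyl]-2,2,4-trimethyl-1,3-dioxolane
Conditions: Me2C(OMe)2, pyridinium p-toluenesulfonate (cat.), CH2Cl2, rt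
Reagents that add atoms: 2,2-dimethoxypropane, COC(C)(C)OC
Why: Acid-catalysed transketalisation ties the tertiary and the primary hydroxyl of the 1,2-diol into a dioxolane (the descriptor changes only through priorities).

Step 5
Reactants: 8 (R)-4-[(benzyloxy)methyl]-2,2,4-trimethyl-1,3-dioxolane
Product: 9 (R)-(2,2,4-trimethyl-1,3-dioxolan-4-yl)methanol
Conditions: H2 (1 atm), 10% Pd/C, EtOAc, rt
Reagents that add atoms: none
Why: Hydrogenolysis of the benzyl ether over palladium leaves the acetonide intact.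

Step 6
Reactants: 9 (R)-(2,2,4-trimethyl-1,3-dioxolan-4-yl)methanol
Product: 10 (S)-2,2,4-trimethyl-1,3-dioxolane-4-carboxylic acid
Conditions: TEMPO (0.2 equiv.), PhI(OAc)2 (2.2 equiv.), MeCN/H2O 1:1, rt
Reagents that add atoms: water, O
Why: Nitroxyl-catalysed oxidation with a hypervalent iodine co-oxidant in wet acetonitrile takes the primary alcohol through the aldehyde hydrate to the acid; the quaternary centre cannot epimerise.

Step 7
Reactants: 11 3-[(tert-butyldimethylsilyl)oxy]propanal
Product: 12 (3S,4S)-1-[(tert-butyldimethylsilyl)oxy]-4-methylhex-5-en-3-ol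
Conditions: cis-2-butene, KOt-Bu, n-BuLi, THF, −78 → −45 °C; (+)-Ipc2BOMe, −78 °C; BF3·OEt2; then 11, −78 °C; NaOH, H2O2, rt
Reagents that add atoms: (Z)-crotyldiisopinocampheylborane, made in the flask from cis-2-butene (C/C=C\C) and (+)-Ipc2BOMe, C/C=C\CB([C@H]1C[C@H]2C[C@@H]([C@@H]1C)C2(C)C)[C@H]1C[C@H]2C[C@@H]([C@@H]1C)C2(C)C
Why: Asymmetric crotylboration (Brown) through a closed chair Zimmerman–Traxler transition state: the Z crotyl geometry gives the syn C3–OH/C4–CH3 relationship and the isopinocampheyl groups derived from (−)-α-pinene direct attack to the Re face of the aldehyde, setting 3S and 4S together.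

Step 8
Reactants: 12 (3S,4S)-1-[(tert-butyldimethylsilyl)oxy]-4-methylhex-5-en-3-ol
Product: 13 (3S,4S)-1-(TBS-oxy)-4-methyl-3-(TES-oxy)hex-5-ene
Conditions: Et3SiCl, imidazole, CH2Cl2, 0 °C → rt
Reagents that add atoms: chlorotriethylsilane, CC[Si](Cl)(CC)CC
Why: Routine silylation of the secondary alcohol; the triethylsilyl group is chosen so that it can later be removed beside a secondary TBS ether.

Step 9
Reactants: 13 (3S,4S)-1-(TBS-oxy)-4-methyl-3-(TES-oxy)hex-5-ene
Product: 15 (3S,4S)-6-(TBS-oxy)-3-methyl-4-(TES-oxy)hexan-1-ol, via B-alkyl-9-BBN adduct 14 (not isolated)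
Conditions: 9-BBN, THF, 0 °C → rt; then NaOH, H2O2, 0 °C
Reagents that add atoms: hydrogen peroxide, OO
Why: Anti-Markovnikov hydroboration of the terminal alkene with a bulky dialkylborane and oxidation with retention gives the primary C6 alcohol; no stereocentre is formed.

Step 10
Reactants: 15 (3S,4S)-6-(TBS-oxy)-3-methyl-4-(TES-oxy)hexan-1-ol
Product: 16 (3S,4S)-6-(TBS-oxy)-3-methyl-4-(TES-oxy)hexanal
Conditions: Dess–Martin periodinane, NaHCO3, CH2Cl2, 0 °C → rt
Reagents that add atoms: none
Why: Dess–Martin oxidation to the aldehyde under buffered conditions; the nearest stereocentre (C4) is β to the carbonyl and cannot epimerise.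

Step 11
Reactants: 16 (3S,4S)-6-(TBS-oxy)-3-methyl-4-(TES-oxy)hexanal; 5 (Z)-3-iodo-5,5-dimethoxypent-2-en-1-ol
Product: 17 (2Z,6S,7S)-9-(TBS-oxy)-3-(2,2-dimethoxyethyl)-6-methyl-7-(TES-oxy)non-2-ene-1,4-diol (both C4 epimers; C4 of this chain = C6)
Conditions: CrCl2 (6 equiv.), NiCl2 (1 mol %), DMSO, rt
Reagents that add atoms: none
Why: Nozaki–Hiyama–Kishi coupling: nickel-catalysed formation of the alkenylchromium species and its chemoselective 1,2-addition to the aldehyde tolerate the free hydroxyl, the acetal and the silyl ethers; C6 is formed without control, which does not matter because it is oxidised in step 13.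

Step 12
Reactants: 17 the C6-epimeric ene-1,4-diol
Product: 18 methyl carbonate of 17 at the primary allylic hydroxyl (C9–OCO2Me; C6–OH free, both epimers)
Conditions: ClCO2Me (1.1 equiv.), pyridine, CH2Cl2, −20 °C
Reagents that add atoms: methyl chloroformate, COC(=O)Cl
Why: Kinetic acylation: the unhindered primary allylic hydroxyl should react with the chloroformate well before the secondary one flanked by the trisubstituted alkene.

Step 13
Reactants: 18 the C9 methyl carbonate with free C6–OH
Product: 19 (2Z,6S,7S)-9-(TBS-oxy)-3-(2,2-dimethoxyethyl)-6-methyl-4-oxo-7-(TES-oxy)non-2-en-1-yl methyl carbonate (C6 enone)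
Conditions: Dess–Martin periodinane, NaHCO3, CH2Cl2, 0 °C → rt
Reagents that add atoms: none
Why: Dess–Martin oxidation of the allylic alcohol converges both C6 epimers on one enone.

Step 14
Reactants: 19 the C6 enone
Product: 20 (2Z,4S,6S,7S)-9-(TBS-oxy)-3-(2,2-dimethoxyethyl)-4-hydroxy-6-methyl-7-(TES-oxy)non-2-en-1-yl methyl carbonate (6S alcohol)
Conditions: (R)-2-methyl-CBS-oxazaborolidine (0.5 equiv.), catecholborane, toluene, −78 °C
Reagents that add atoms: none
Why: Corey–Bakshi–Shibata reduction: the branched alkenyl group acts as the large substituent and the (R)-oxazaborolidine directs hydride to the face that gives the 6S allylic alcohol, 1,2-reduction being ensured by catecholborane at low temperature.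

Step 15
Reactants: 20 the 6S allylic alcohol
Product: 21 (2Z,4S,6S,7S)-4,9-bis(TBS-oxy)-3-(2,2-dimethoxyethyl)-6-methyl-7-(TES-oxy)non-2-en-1-yl methyl carbonate
Conditions: TBSCl, imidazole, DMF, 35 °C
Reagents that add atoms: tert-butyldimethylsilyl chloride, CC(C)(C)[Si](C)(C)Cl
Why: Silylation of the allylic alcohol under imidazole catalysis; a silyl chloride is used instead of a triflate so that the dimethyl acetal is not touched.

Step 16
Reactants: 21 the tris-silyl ether
Product: 22 (2Z,4S,6S,7S)-4-(TBS-oxy)-3-(2,2-dimethoxyethyl)-7,9-dihydroxy-6-methylnon-2-en-1-yl methyl carbonate (C1–OH and C3–OH free)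
Conditions: HF·pyridine, pyridine, THF, 0 °C → rt
Reagents that add atoms: none
Why: Selective desilylation: buffered fluoride should cleave the triethylsilyl ether and the primary TBS ether far faster than the hindered secondary allylic TBS ether.

Step 17
Reactants: 22 the dihydroxy allylic carbonate
Product: 23 2-[(2S,3S,5S,6R)-5-(TBS-oxy)-6-(2,2-dimethoxyethyl)-6-ethenyl-3-methyltetrahydro-2H-pyran-2-yl]ethan-1-ol
Conditions: Pd(PPh3)4 (5 mol %), THF, 40 °C, high dilution
Reagents that add atoms: none
Why: Tsuji–Trost allylic etherification: zerovalent palladium ionises the carbonate to a π-allyl complex and methoxide, and the C3 alkoxide closes the six-membered ring at the more substituted terminus C7 (6-exo) through a chair in which the C3 chain, the C6 silyloxy group and the metal-bound allyl unit are equatorial, which should give the 7R ether with the vinyl group cis to the C3 substituent; the primary hydroxyl would have to form an eight-membered ring and stays free.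

Step 18
Reactants: 23 the tetrahydropyran alcohol
Product: 24 2-[(2S,3S,5S,6R)-5-(TBS-oxy)-6-(2,2-dimethoxyethyl)-6-ethenyl-3-methyltetrahydro-2H-pyran-2-yl]acetic acid
Conditions: TEMPO (0.2 equiv.), PhI(OAc)2 (2.2 equiv.), MeCN/pH 7 phosphate buffer, rt
Reagents that add atoms: water, O
Why: Nitroxyl-catalysed oxidation of the primary alcohol to the acid under buffered conditions that spare the vinyl group, the acetal and the silyl ether.

Step 19
Reactants: 24 the tetrahydropyranyl acetic acid
Product: 26 3-diazo-1-[(2S,3S,5S,6R)-5-(TBS-oxy)-6-(2,2-dimethoxyethyl)-6-ethenyl-3-methyltetrahydro-2H-pyran-2-yl]butan-2-one, via mixed anhydride 25 (not isolated)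
Conditions: i-BuOCOCl, Et3N, Et2O, −20 °C; then CH3CHN2 (Et2O, freshly distilled from N-ethyl-N-nitrosourea/KOH), 0 °C
Reagents that add atoms: diazoethane, CC=[N+]=[N-]
Why: Acylation of a diazoalkane by a mixed carbonic anhydride (Arndt–Eistert-type diazoketone synthesis) proceeds without acid and so spares the acetal and the silyl ether.

Step 20
Reactants: 26 the 2-vinyltetrahydropyran diazo ethyl ketone
Product: 28 (1S,2S,4S,5Z,8S)-4-(TBS-oxy)-5-(2,2-dimethoxyethyl)-2,8-dimethyl-11-oxabicyclo[6.2.1]undec-5-en-9-one, via oxonium ylide 27 (not isolated)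
Conditions: Cu(CF3COCHCOCF3)2 (5 mol %), CH2Cl2, reflux, slow addition of 26
Reagents that add atoms: none
Why: Copper-catalysed loss of nitrogen gives an electrophilic carbenoid at C10 that is captured by the tetrahydropyran oxygen to form the bicyclic oxonium ylide 27, which rearranges by a concerted [2,3]-sigmatropic shift in which C10 bonds to the vinyl terminus C9 while O11–C7 breaks and C7=C8 forms. The closest known reaction type is metal-carbenoid oxonium-ylide formation followed by [2,3]-rearrangement of 2-vinyl cyclic ethers to oxygen-bridged medium rings. The five-membered ketone ring closes by attack of the ether oxygen on the carbenoid carbon (five-membered O11–C10 closure), and the nine-membered oxacycle, hence the ten-membered carbocycle, arises by three-atom ring expansion of the six-membered ether through a five-centre envelope transition state, not by end-to-end cyclisation. The new quaternary centre C10 is fixed by C3, because the oxygen bridge can span C3 and C10 only when C4 and C9 are cis on the five-membered ring, while C7 ceases to be a stereocentre. The step needs oxygen capture to outrun 1,2-hydride migration from the C14 methyl and C–H insertion, which the ether oxygen held five atoms from the carbenoid carbon and the electrophilic copper carbenoid should secure, and it needs the ring-cis (Z) C7=C8 geometry, which this catalyst favours and which is the only alkene geometry that avoids a trans double bond in the nine-membered ring.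

Step 21
Reactants: 28 the bridged ketone
Product: 29 the (1S) alcohol of 28 [(1S,2S,4S,5Z,8S,9S)-…-undec-5-en-9-ol; hydroxyl turned toward the carbocyclic bridge]
Conditions: NaBH4, MeOH, 0 °C
Reagents that add atoms: none
Why: Borohydride reduction of the ketone; hydride should arrive from the side of the one-atom ether bridge, away from the six-carbon bridge, so the hydroxyl points toward the carbocycle (this centre is temporary).

Step 22
Reactants: 29 the C1 alcohol
Product: 30 the C1 PMB ether of 29
Conditions: NaH, 4-MeOC6H4CH2Cl, n-Bu4NI (cat.), DMF, 0 °C → rt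
Reagents that add atoms: 4-methoxybenzyl chloride, COc1ccc(CCl)cc1
Why: Williamson etherification of the sodium alkoxide under iodide catalysis masks C1 as an ether that is stable to borane, base and acid and is removable by oxidation.

Step 23
Reactants: 30 the PMB ether with the Z C7=C8 alkene
Product: 32 the C8 alcohol [H added at C7, OH at C8; (1S,3S,4S,6S,7R,8S,10S) by germacrane numbering, C7 and C8 with the spatial arrangement of the target], via C8 alkylborane 31 (not isolated)
Conditions: BH3·THF, THF, 0 °C → rt; then NaOH, H2O2, 0 °C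
Reagents that add atoms: hydrogen peroxide, OO
Why: Hydroboration–oxidation: B–H adds syn across the Z alkene with boron on the less substituted C8, and allylic 1,3-strain with C9 keeps C6–H in the alkene plane so that ring carbon C5 and the ether bridge shield one face and borane adds to the other (the face of the outward-pointing silyloxy group), which places C7–H cis to C6–H and sets C8; oxidation goes with retention.

Step 24
Reactants: 32 the C8 alcohol; 10 (S)-2,2,4-trimethyl-1,3-dioxolane-4-carboxylic acid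
Product: 34 the C8 ester of 32 with acid 10, via Yamaguchi mixed anhydride 33 (not isolated)
Conditions: 10, 2,4,6-Cl3C6H2COCl, Et3N, THF, rt; then 32, DMAP, toluene, 40 °C
Reagents that add atoms: none
Why: Yamaguchi esterification: DMAP attacks the mixed anhydride at the less hindered carbonyl and the acylpyridinium acylates the secondary C8 alcohol; no stereocentre is involved and the acid has no α-hydrogen.

Step 25
Reactants: 34 the C8 ester
Product: 35 the lactol (C6–O–C12 hemiacetal, cis-fused at C6/C7, both anomers)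
Conditions: 48% aq. HF/MeCN (1:19), 0 °C → rt
Reagents that add atoms: water, O
Why: Aqueous HF removes the TBS ether and hydrolyses the dimethyl acetal, and the 4-hydroxy aldehyde closes to the five-membered lactol (5-exo hemiacetalisation); the ester-deactivated acetonide and the PMB ether should survive, and acid avoids acyl migration from O8.

Step 26
Reactants: 35 the lactol
Product: 36 the cis-fused γ-lactone (6S,7S,8S)
Conditions: n-Pr4N[RuO4] (5 mol %), N-methylmorpholine N-oxide, 4 Å sieves, CH2Cl2, rt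
Reagents that add atoms: none
Why: Ley–Griffith oxidation of the lactol to the γ-lactone; the cis ring fusion was fixed in step 23.

Step 27
Reactants: 36 the cis-lactone
Product: 40 the α-methylene lactone (C11=C13), via lithium enolate 37 (not isolated), via Mannich base 38 (not isolated), via ammonium iodide 39 (not isolated)
Conditions: LiN(i-Pr)2, THF, −78 °C; Me2N=CH2 I, −78 °C → rt; then MeI, MeOH, rt; then NaHCO3, H2O/CH2Cl2
Reagents that add atoms: Eschenmoser's salt (N,N-dimethylmethyleneiminium iodide), C=[N+](C)C.[I-]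
Why: Mannich methylenation: the lactone enolate (the C8 ester has no α-hydrogen) is aminomethylated, and quaternisation followed by mild base-induced β-elimination of trimethylamine gives the exocyclic alkene; C11 becomes sp2, so its transient configuration is irrelevant.

Step 28
Reactants: 40 the α-methylene lactone PMB ether
Product: 41 the C1 alcohol
Conditions: DDQ, CH2Cl2/pH 7 buffer (10:1), 0 °C → rt
Reagents that add atoms: none
Why: Oxidative cleavage of the 4-methoxybenzyl ether by DDQ through a benzylic oxocarbenium ion is neutral and leaves the methylene lactone, the esters and the acetonide untouched.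

Step 29
Reactants: 41 the C1 alcohol
Product: 42 the C1 ketone
Conditions: Dess–Martin periodinane, NaHCO3, CH2Cl2, 0 °C → rt
Reagents that add atoms: none
Why: Dess–Martin oxidation of the secondary alcohol restores the C1 ketone and removes the temporary stereocentre.

Step 30
Reactants: 42 the C1 ketone
Product: 44 the 3(2H)-furanone acetonide (C2=C3), via trimethylsilyl enol ether 43 (not isolated)
Conditions: Me3SiOTf, Et3N, CH2Cl2, −78 → 0 °C; then Pd(OAc)2 (1.1 equiv.), MeCN, rt
Reagents that add atoms: none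
Why: Saegusa–Ito dehydrogenation: the ketone can enolise only toward C2 (C10 is quaternary), and palladation of the silyl enol ether at C2 followed by β-hydride elimination of C3–H gives the 3(2H)-furanone.

Step 31
Reactants: 44 the furanone acetonide
Product: 45 the target, CNP0263764.3
Conditions: CF3CO2H/H2O (4:1), CH2Cl2, 0 °C
Reagents that add atoms: none
Why: Acid hydrolysis of the isopropylidene ketal releases the tertiary/primary diol; the furanone and the α-methylene lactone are stable to aqueous acid.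

**Compound list**

1 | 4,4-dimethoxybut-1-yne | C#CCC(OC)OC | starting material
2 | lithium 4,4-dimethoxybut-1-yn-1-ide | [Li]C#CCC(OC)OC | intermediate (not isolated)
3 | 5,5-dimethoxypent-2-yn-1-ol | OCC#CCC(OC)OC | intermediate
4 | sodium alkenylaluminate (five-membered O–Al–C7 ate complex) | COC(OC)CC1=CCO[Al-]1(OCCOC)OCCOC.[Na+] | intermediate (not isolated)
5 | (Z)-3-iodo-5,5-dimethoxypent-2-en-1-ol | OC/C=C(\I)CC(OC)OC | intermediate
6 | (S)-2-methylglycidol | C[C@]1(CO)CO1 | starting material
7 | (S)-3-(benzyloxy)-2-methylpropane-1,2-diol | C[C@](O)(CO)COCc1ccccc1 | intermediate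
8 | (R)-4-[(benzyloxy)methyl]-2,2,4-trimethyl-1,3-dioxolane | C[C@@]1(COCc2ccccc2)COC(C)(C)O1 | intermediate
9 | (R)-(2,2,4-trimethyl-1,3-dioxolan-4-yl)methanol | C[C@@]1(CO)COC(C)(C)O1 | intermediate
10 | (S)-2,2,4-trimethyl-1,3-dioxolane-4-carboxylic acid | C[C@@]1(C(=O)O)COC(C)(C)O1 | intermediate
11 | 3-[(tert-butyldimethylsilyl)oxy]propanal | O=CCCO[Si](C)(C)C(C)(C)C | starting material
12 | (3S,4S)-1-[(tert-butyldimethylsilyl)oxy]-4-methylhex-5-en-3-ol | C=C[C@H](C)[C@@H](O)CCO[Si](C)(C)C(C)(C)C | intermediate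
13 | (3S,4S)-1-(TBS-oxy)-4-methyl-3-(TES-oxy)hex-5-ene | C=C[C@H](C)[C@@H](O[Si](CC)(CC)CC)CCO[Si](C)(C)C(C)(C)C | intermediate
14 | B-alkyl-9-borabicyclo[3.3.1]nonane adduct of 13 (boron on C6) | C1CCC2CCCC1B2CC[C@H](C)[C@@H](O[Si](CC)(CC)CC)CCO[Si](C)(C)C(C)(C)C | intermediate (not isolated)
15 | (3S,4S)-6-(TBS-oxy)-3-methyl-4-(TES-oxy)hexan-1-ol | OCC[C@H](C)[C@@H](O[Si](CC)(CC)CC)CCO[Si](C)(C)C(C)(C)C | intermediate
16 | (3S,4S)-6-(TBS-oxy)-3-methyl-4-(TES-oxy)hexanal | O=CC[C@H](C)[C@@H](O[Si](CC)(CC)CC)CCO[Si](C)(C)C(C)(C)C | intermediate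
17 | (2Z,6S,7S)-9-(TBS-oxy)-3-(2,2-dimethoxyethyl)-6-methyl-7-(TES-oxy)non-2-ene-1,4-diol (C6 epimers) | OC/C=C(/CC(OC)OC)C(O)C[C@H](C)[C@@H](O[Si](CC)(CC)CC)CCO[Si](C)(C)C(C)(C)C | intermediate
18 | C9 methyl carbonate of 17 (C6 epimers) | COC(=O)OC/C=C(/CC(OC)OC)C(O)C[C@H](C)[C@@H](O[Si](CC)(CC)CC)CCO[Si](C)(C)C(C)(C)C | intermediate
19 | (2Z,6S,7S)-9-(TBS-oxy)-3-(2,2-dimethoxyethyl)-6-methyl-4-oxo-7-(TES-oxy)non-2-en-1-yl methyl carbonate | COC(=O)OC/C=C(/CC(OC)OC)C(=O)C[C@H](C)[C@@H](O[Si](CC)(CC)CC)CCO[Si](C)(C)C(C)(C)C | intermediate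
20 | (2Z,4S,6S,7S)-9-(TBS-oxy)-3-(2,2-dimethoxyethyl)-4-hydroxy-6-methyl-7-(TES-oxy)non-2-en-1-yl methyl carbonate | COC(=O)OC/C=C(/CC(OC)OC)[C@@H](O)C[C@H](C)[C@@H](O[Si](CC)(CC)CC)CCO[Si](C)(C)C(C)(C)C | intermediate
21 | (2Z,4S,6S,7S)-4,9-bis(TBS-oxy)-3-(2,2-dimethoxyethyl)-6-methyl-7-(TES-oxy)non-2-en-1-yl methyl carbonate | COC(=O)OC/C=C(/CC(OC)OC)[C@@H](O[Si](C)(C)C(C)(C)C)C[C@H](C)[C@@H](O[Si](CC)(CC)CC)CCO[Si](C)(C)C(C)(C)C | intermediate
22 | (2Z,4S,6S,7S)-4-(TBS-oxy)-3-(2,2-dimethoxyethyl)-7,9-dihydroxy-6-methylnon-2-en-1-yl methyl carbonate | COC(=O)OC/C=C(/CC(OC)OC)[C@@H](O[Si](C)(C)C(C)(C)C)C[C@H](C)[C@@H](O)CCO | intermediate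
23 | 2-[(2S,3S,5S,6R)-5-(TBS-oxy)-6-(2,2-dimethoxyethyl)-6-ethenyl-3-methyltetrahydro-2H-pyran-2-yl]ethan-1-ol | OCC[C@@H]1O[C@@](C=C)(CC(OC)OC)[C@@H](O[Si](C)(C)C(C)(C)C)C[C@@H]1C | intermediate
24 | 2-[(2S,3S,5S,6R)-5-(TBS-oxy)-6-(2,2-dimethoxyethyl)-6-ethenyl-3-methyltetrahydro-2H-pyran-2-yl]acetic acid | OC(=O)C[C@@H]1O[C@@](C=C)(CC(OC)OC)[C@@H](O[Si](C)(C)C(C)(C)C)C[C@@H]1C | intermediate
25 | isobutyl carbonic mixed anhydride of 24 | CC(C)COC(=O)OC(=O)C[C@@H]1O[C@@](C=C)(CC(OC)OC)[C@@H](O[Si](C)(C)C(C)(C)C)C[C@@H]1C | intermediate (not isolated)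
26 | 3-diazo-1-[(2S,3S,5S,6R)-5-(TBS-oxy)-6-(2,2-dimethoxyethyl)-6-ethenyl-3-methyltetrahydro-2H-pyran-2-yl]butan-2-one | CC(=[N+]=[N-])C(=O)C[C@@H]1O[C@@](C=C)(CC(OC)OC)[C@@H](O[Si](C)(C)C(C)(C)C)C[C@@H]1C | intermediate
27 | bicyclic oxonium ylide (O11 bonded to C3, C7 and C10; carbanion at C10) | C[C-]1C(=O)C[C@@H]2[O+]1[C@@](C=C)(CC(OC)OC)[C@@H](O[Si](C)(C)C(C)(C)C)C[C@@H]2C | intermediate (not isolated)
28 | (1S,2S,4S,5Z,8S)-4-(TBS-oxy)-5-(2,2-dimethoxyethyl)-2,8-dimethyl-11-oxabicyclo[6.2.1]undec-5-en-9-one | C[C@H]1C[C@H](O[Si](C)(C)C(C)(C)C)/C(CC(OC)OC)=C\C[C@]2(C)O[C@H]1CC2=O | intermediate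
29 | (1S,2S,4S,5Z,8S,9S)-4-(TBS-oxy)-5-(2,2-dimethoxyethyl)-2,8-dimethyl-11-oxabicyclo[6.2.1]undec-5-en-9-ol (germacrane 1S alcohol) | C[C@H]1C[C@H](O[Si](C)(C)C(C)(C)C)/C(CC(OC)OC)=C\C[C@]2(C)O[C@H]1C[C@@H]2O | intermediate
30 | C1 PMB ether of 29 | C[C@H]1C[C@H](O[Si](C)(C)C(C)(C)C)/C(CC(OC)OC)=C\C[C@]2(C)O[C@H]1C[C@@H]2OCc1ccc(OC)cc1 | intermediate
31 | C8 alkylborane from 30 (BH2 on C8, H on C7) | C[C@H]1C[C@H](O[Si](C)(C)C(C)(C)C)[C@H](CC(OC)OC)[C@@H](B)C[C@]2(C)O[C@H]1C[C@@H]2OCc1ccc(OC)cc1 | intermediate (not isolated)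
32 | C8 alcohol, germacrane (1S,3S,4S,6S,7R,8S,10S) | C[C@H]1C[C@H](O[Si](C)(C)C(C)(C)C)[C@H](CC(OC)OC)[C@@H](O)C[C@]2(C)O[C@H]1C[C@@H]2OCc1ccc(OC)cc1 | intermediate
33 | (S)-2,2,4-trimethyl-1,3-dioxolane-4-carboxylic 2,4,6-trichlorobenzoic anhydride | C[C@@]1(C(=O)OC(=O)c2c(Cl)cc(Cl)cc2Cl)COC(C)(C)O1 | intermediate (not isolated)
34 | C8 (S)-2,2,4-trimethyl-1,3-dioxolane-4-carboxylate of 32 | C[C@H]1C[C@H](O[Si](C)(C)C(C)(C)C)[C@H](CC(OC)OC)[C@@H](OC(=O)[C@]3(C)COC(C)(C)O3)C[C@]2(C)O[C@H]1C[C@@H]2OCc1ccc(OC)cc1 | intermediate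
35 | cis-fused lactol (C6–O–C12–OH, C12 anomers) | C[C@H]1C[C@@H]4OC(O)C[C@@H]4[C@@H](OC(=O)[C@]3(C)COC(C)(C)O3)C[C@]2(C)O[C@H]1C[C@@H]2OCc1ccc(OC)cc1 | intermediate
36 | cis-fused γ-lactone, germacrane (1S,3S,4S,6S,7S,8S,10S) | C[C@H]1C[C@@H]4OC(=O)C[C@@H]4[C@@H](OC(=O)[C@]3(C)COC(C)(C)O3)C[C@]2(C)O[C@H]1C[C@@H]2OCc1ccc(OC)cc1 | intermediate
37 | lithium enolate of lactone 36 | C[C@H]1C[C@@H]4OC(O[Li])=C[C@@H]4[C@@H](OC(=O)[C@]3(C)COC(C)(C)O3)C[C@]2(C)O[C@H]1C[C@@H]2OCc1ccc(OC)cc1 | intermediate (not isolated)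
38 | C11 (dimethylamino)methyl lactone (C11 epimers) | C[C@H]1C[C@@H]4OC(=O)C(CN(C)C)[C@@H]4[C@@H](OC(=O)[C@]3(C)COC(C)(C)O3)C[C@]2(C)O[C@H]1C[C@@H]2OCc1ccc(OC)cc1 | intermediate (not isolated)
39 | C11 (trimethylammonio)methyl lactone iodide | C[C@H]1C[C@@H]4OC(=O)C(C[N+](C)(C)C)[C@@H]4[C@@H](OC(=O)[C@]3(C)COC(C)(C)O3)C[C@]2(C)O[C@H]1C[C@@H]2OCc1ccc(OC)cc1.[I-] | intermediate (not isolated)
40 | α-methylene lactone, C1 PMB ether | C[C@H]1C[C@@H]4OC(=O)C(=C)[C@@H]4[C@@H](OC(=O)[C@]3(C)COC(C)(C)O3)C[C@]2(C)O[C@H]1C[C@@H]2OCc1ccc(OC)cc1 | intermediate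
41 | α-methylene lactone, C1 alcohol | C[C@H]1C[C@@H]4OC(=O)C(=C)[C@@H]4[C@@H](OC(=O)[C@]3(C)COC(C)(C)O3)C[C@]2(C)O[C@H]1C[C@@H]2O | intermediate
42 | α-methylene lactone, C1 ketone | C[C@H]1C[C@@H]4OC(=O)C(=C)[C@@H]4[C@@H](OC(=O)[C@]3(C)COC(C)(C)O3)C[C@]2(C)O[C@H]1CC2=O | intermediate
43 | trimethylsilyl enol ether of 42 (C1=C2) | C[C@H]1C[C@@H]4OC(=O)C(=C)[C@@H]4[C@@H](OC(=O)[C@]3(C)COC(C)(C)O3)C[C@]2(C)O[C@H]1C=C2O[Si](C)(C)C | intermediate (not isolated)
44 | 3(2H)-furanone with the side-chain acetonide | C[C@H]1C[C@@H]4OC(=O)C(=C)[C@@H]4[C@@H](OC(=O)[C@]3(C)COC(C)(C)O3)C[C@]2(C)OC1=CC2=O | intermediate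
45 | CNP0263764.3, germacrane (4S,6S,7S,8S,10S), (2S)-2,3-dihydroxy-2-methylpropanoate at C8 | C[C@H]1C[C@@H]4OC(=O)C(=C)[C@@H]4[C@@H](OC(=O)[C@@](C)(O)CO)C[C@]2(C)OC1=CC2=O | target

**Step count**

Total: 31 steps (2 for iodide 5, 4 for acid 10, 25 in the main line). Longest linear sequence: 25 steps, from 11 to 45 (steps 7–31).

**Steps most likely to fail**

Step 20. The methyl-bearing carbenoid may undergo 1,2-hydride migration to an enone faster than the ether oxygen captures it, or the rearrangement may give the alkene with poor geometric control. The fallback uses a carbenoid with no hydrogen next to the carbene carbon and introduces C14 afterwards. It sets out from 24: activation with carbonyldiimidazole and condensation with LiCH2SO2Ph would give the β-keto sulfone F1. Diazo transfer (4-acetamidobenzenesulfonyl azide, Et3N, MeCN) would give the α-diazo-β-keto sulfone F2. Rh2(OAc)4 or Cu(CF3COCHCOCF3)2 should effect the same oxygen capture and [2,3] shift to the bridged α-sulfonyl ketone F3. Reductive desulfonylation with LiC10H8 in THF at −78 °C, then MeI on the resulting bridgehead enolate, would place the methyl on C10 regiospecifically (its configuration is forced by the bridge). The fallback comes back to the route at 28.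

Step 23. If the nine-membered ring also populates the conformer with the C6 silyloxy group turned into the alkene plane, borane would add to the opposite face and give the C7/C8 diastereomer. The fallback ties O6 to C12 before the alkene is touched. It sets out from 30: n-Bu4NF in THF would give the allylic alcohol F5, and pyridinium p-toluenesulfonate in MeOH would close the cyclic methyl acetal F6 (five-membered ring O6–C6–C7–C11–C12, with C7=C8 now exocyclic to it). That ring holds O6 away from the inside position, so hydroboration–oxidation (BH3·THF; NaOH, H2O2) can only come from the face anti to C5 and should give the cis-fused C8 alcohol F7. Yamaguchi esterification with 10 would give the ester F8, and aqueous acetic acid in THF would hydrolyse the methyl acetal. The fallback comes back to the route at 35.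

Step 17. Ionisation of the hindered trisubstituted carbonate may be followed by β-hydride elimination to a diene, or by attack at the wrong position, instead of forming the tetrasubstituted C7–O bond. The fallback avoids a π-allyl intermediate. It sets out from 22: K2CO3 in MeOH would cleave the carbonate to the triol F4. A cationic gold catalyst (Ph3PAuCl/AgOTf, 4 Å sieves, CH2Cl2) should then effect a dehydrative SN2′ cyclisation of this monoallylic diol by anti-alkoxyauration of C7=C8 by the C3 hydroxyl and anti-elimination of the C9 hydroxyl. The fallback comes back to the route at 23.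

**Further compounds**

F1 | step 20 | 1-(phenylsulfonyl)-3-[(2S,3S,5S,6R)-5-(TBS-oxy)-6-(2,2-dimethoxyethyl)-6-ethenyl-3-methyltetrahydro-2H-pyran-2-yl]propan-2-one | O=C(CS(=O)(=O)c1ccccc1)C[C@@H]1O[C@@](C=C)(CC(OC)OC)[C@@H](O[Si](C)(C)C(C)(C)C)C[C@@H]1C
F2 | step 20 | 1-diazo-1-(phenylsulfonyl)-3-[(2S,3S,5S,6R)-5-(TBS-oxy)-6-(2,2-dimethoxyethyl)-6-ethenyl-3-methyltetrahydro-2H-pyran-2-yl]propan-2-one | O=C(C(=[N+]=[N-])S(=O)(=O)c1ccccc1)C[C@@H]1O[C@@](C=C)(CC(OC)OC)[C@@H](O[Si](C)(C)C(C)(C)C)C[C@@H]1C
F3 | step 20 | bridged ketone as 28 with phenylsulfonyl in place of the C10 methyl | C[C@H]1C[C@H](O[Si](C)(C)C(C)(C)C)/C(CC(OC)OC)=C\C[C@]2(S(=O)(=O)c3ccccc3)O[C@H]1CC2=O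
F4 | step 17 | (2Z,4S,6S,7S)-4-(TBS-oxy)-3-(2,2-dimethoxyethyl)-6-methylnon-2-ene-1,7,9-triol | OC/C=C(/CC(OC)OC)[C@@H](O[Si](C)(C)C(C)(C)C)C[C@H](C)[C@@H](O)CCO
F5 | step 23 | C6 allylic alcohol (30 without the TBS group) | C[C@H]1C[C@H](O)/C(CC(OC)OC)=C\C[C@]2(C)O[C@H]1C[C@@H]2OCc1ccc(OC)cc1
F6 | step 23 | cyclic methyl acetal (O6–C12) with exocyclic Z C7=C8 | C[C@H]1C[C@@H]4OC(OC)C/C4=C/C[C@]2(C)O[C@H]1C[C@@H]2OCc1ccc(OC)cc1
F7 | step 23 | C8 alcohol of the cis-fused cyclic methyl acetal | C[C@H]1C[C@@H]4OC(OC)C[C@@H]4[C@@H](O)C[C@]2(C)O[C@H]1C[C@@H]2OCc1ccc(OC)cc1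
F8 | step 23 | C8 (S)-2,2,4-trimethyl-1,3-dioxolane-4-carboxylate of the cyclic methyl acetal | C[C@H]1C[C@@H]4OC(OC)C[C@@H]4[C@@H](OC(=O)[C@]3(C)COC(C)(C)O3)C[C@]2(C)O[C@H]1C[C@@H]2OCc1ccc(OC)cc1
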